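**Retrosynthetic overview**

1. The target is a ten-membered carbocycle (C3a–C11a) trans-fused to an α-methylidene γ-lactone and acylated at O5. The C5 ester is put on last (Yamaguchi), after the C4 carbinol has been inverted and masked in one Mitsunobu step.
2. Key disconnection C3a–C4: the unit CH2=C3–C3a(H)–C4(H)OH of the lactone ring and its neighbour is a homoallylic alcohol, the retron of a carbonyl allylation with allylic transposition. The precursor is an open-chain C4 aldehyde carrying a 3-(bromomethyl)butenolide; the CrCl2-mediated addition closes the ten-membered ring, sets C3a and unveils the exocyclic methylidene.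
3. The open chain comes from a Z-selective Wittig union (C6=C7) of a glycerate-derived α-silyloxy methyl ketone with an ylide. The ylide's C9=C10 bond stems from a Z-vinyl iodide and its C11a centre from (R)-epichlorohydrin; the butenolide is then closed by ring-closing metathesis.
4. Ring order: oxirane of the side-chain acid (made apart, Sharpless epoxidation), five-membered lactone ring (step 16), ten-membered ring (step 19).

Key step: step 19

Remark: locants are those of cyclodeca[b]furan-2(3H)-one (O1, C2=O, C3=CH2, C3a, C4–OH, C5–O-acyl, C6(Me)=C7, C8, C9=C10(Me), C11, C11a); the five starting materials are taken as commercial.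

**Route**

Step 1
Reactants: 1 methyl (4S)-2,2-dimethyl-1,3-dioxolane-4-carboxylate
Product: 2 methyl (2S)-2,3-dihydroxypropanoate
Conditions: Dowex 50W (H+ form), MeOH, rt
Reagents that add atoms: none
Why: Acid-catalysed transacetalisation to methanol removes the isopropylidene group without touching the ester or the stereocentre.

Step 2
Reactants: 2 methyl (2S)-2,3-dihydroxypropanoate
Product: 3 methyl (2S)-2,3-bis[(tert-butyldimethylsilyl)oxy]propanoate
Conditions: t-BuMe2SiCl, imidazole, DMF, rt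
Reagents that add atoms: tert-butyldimethylsilyl chloride, CC(C)(C)[Si](C)(C)Cl
Why: Imidazole-promoted silyl ether formation protects both hydroxyls.

Step 3
Reactants: 3 bis-silyl ester
Product: 4 (2S)-2,3-bis[(tert-butyldimethylsilyl)oxy]-N-methoxy-N-methylpropanamide
Conditions: MeNH(OMe)·HCl, i-PrMgCl, THF, −20 → 0 °C
Reagents that add atoms: N-methoxymethanamine hydrochloride, CNOC.Cl
Why: Weinreb amide formation by aminolysis of the ester with the magnesium amide, so that the next Grignard addition stops at the ketone.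

Step 4
Reactants: 4 Weinreb amide
Product: 5 (3S)-3,4-bis[(tert-butyldimethylsilyl)oxy]butan-2-one
Conditions: MeMgBr, THF, −78 → 0 °C
Reagents that add atoms: methylmagnesium bromide, C[Mg]Br
Why: Grignard addition to the Weinreb amide gives the methyl ketone through the stable chelated tetrahedral intermediate, leaving the α-stereocentre untouched.

Step 5
Reactants: 6 3-[(tert-butyldimethylsilyl)oxy]propanal
Product: 7 tert-butyl{[(3Z)-4-iodopent-3-en-1-yl]oxy}dimethylsilane
Conditions: EtPPh3I, n-BuLi, THF, 0 °C; I2, −78 °C; NaN(SiMe3)2, −20 °C; then 6, −78 °C → rt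
Reagents that add atoms: ethyltriphenylphosphonium iodide, CC[P+](c1ccccc1)(c1ccccc1)c1ccccc1.[I-]; iodine, II
Why: Wittig reaction with the α-iodo ylide Ph3P=C(I)CH3 (Stork–Zhao-type olefination) places iodine cis to the chain and so fixes the Z geometry of the later C9=C10 bond.

Step 6
Reactants: 7 (Z)-vinyl iodide; 8 (2R)-2-(chloromethyl)oxirane
Product: 10 (2R,4Z)-7-[(tert-butyldimethylsilyl)oxy]-1-chloro-4-methylhept-4-en-2-ol, via alkenyllithium 9 (not isolated)
Conditions: t-BuLi (2 equiv), Et2O, −78 °C; then 8, BF3·OEt2, −78 °C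
Reagents that add atoms: none
Why: Iodine–lithium exchange with retention of alkene geometry, then BF3-assisted SN2 opening of the epoxide at its CH2 terminus; the later C11a centre comes unchanged from 8.

Step 7
Reactants: 10 chlorohydrin
Product: 12 (3R,5Z)-8-[(tert-butyldimethylsilyl)oxy]-5-methylocta-1,5-dien-3-ol, via terminal epoxide 11 (not isolated)
Conditions: Me3SI, n-BuLi (excess), THF, −20 °C → rt
Reagents that add atoms: trimethylsulfonium iodide, C[S+](C)C.[I-]
Why: Excess dimethylsulfonium methylide first closes the chlorohydrin to the epoxide, then opens it at CH2 and eliminates Me2S (epoxide-to-allylic-alcohol one-carbon homologation); the carbinol centre is not touched.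

Step 8
Reactants: 12 silyl ether
Product: 13 (3R,5Z)-5-methylocta-1,5-diene-3,8-diol
Conditions: Bu4NF, THF, 0 °C → rt
Reagents that add atoms: none
Why: Fluoride cleavage of the primary silyl ether.

Step 9
Reactants: 13 diol
Product: 14 (3R,5Z)-8-iodo-5-methylocta-1,5-dien-3-ol
Conditions: I2, PPh3, imidazole, CH2Cl2, 0 °C
Reagents that add atoms: iodine, II
Why: Appel-type iodination should be selective for the primary over the secondary allylic hydroxyl.

Step 10
Reactants: 14 primary iodide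
Product: 15 [(3Z,6R)-6-hydroxy-4-methylocta-3,7-dien-1-yl]triphenylphosphonium iodide
Conditions: PPh3, MeCN, 80 °C
Reagents that add atoms: triphenylphosphine, c1ccc(cc1)P(c1ccccc1)c1ccccc1
Why: SN2 quaternisation of PPh3 by the primary iodide gives the Wittig salt.

Step 11
Reactants: 16 methyl (2Z)-2-methylbut-2-enoate
Product: 17 (2Z)-2-methylbut-2-en-1-ol
Conditions: i-Bu2AlH, CH2Cl2, −78 → 0 °C
Reagents that add atoms: none
Why: Hydride reduction of the ester to the allylic alcohol without Z/E isomerisation.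

Step 12
Reactants: 17 (Z)-allylic alcohol
Product: 18 [(2S,3R)-2,3-dimethyloxiran-2-yl]methanol
Conditions: Ti(OiPr)4 (cat.), L-(+)-diethyl tartrate (cat.), t-BuOOH, 4 Å MS, CH2Cl2, −20 °C
Reagents that add atoms: tert-butyl hydroperoxide, CC(C)(C)OO
Why: Sharpless asymmetric epoxidation; L-(+)-tartrate directs oxygen to the face that gives the (2S,3R) epoxy alcohol, and the Z alkene fixes the trans relation of the two methyl groups.

Step 13
Reactants: 18 epoxy alcohol
Product: 19 (2R,3R)-2,3-dimethyloxirane-2-carboxylic acid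
Conditions: RuCl3·xH2O (cat.), NaIO4, MeCN/EtOAc/H2O, 0 °C → rt
Reagents that add atoms: water, O
Why: RuO4-catalysed oxidation of the primary alcohol to the acid leaves the oxirane and both stereocentres untouched.

Step 14
Reactants: 15 phosphonium iodide; 5 α-silyloxy methyl ketone
Product: 21 (3R,5Z,8Z,10R)-10,11-bis[(tert-butyldimethylsilyl)oxy]-5,9-dimethylundeca-1,5,8-trien-3-ol, via potassium alkoxide ylide 20 (not isolated)
Conditions: 15, KN(SiMe3)2 (2 equiv), THF, −78 → 0 °C; then 5, −78 °C → rt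
Reagents that add atoms: none
Why: Wittig reaction of a non-stabilised ylide with an α-silyloxy methyl ketone is Z-selective (oxygen-bearing carbon cis to the new chain) and so sets the C6=C7 geometry; the free hydroxyl travels as its alkoxide.

Step 15
Reactants: 21 trienol; 22 2-(bromomethyl)prop-2-enoic acid
Product: 23 (3R,5Z,8Z,10R)-10,11-bis[(tert-butyldimethylsilyl)oxy]-5,9-dimethylundeca-1,5,8-trien-3-yl 2-(bromomethyl)prop-2-enoate
Conditions: DIC, DMAP (cat.), CH2Cl2, −20 → 0 °C
Reagents that add atoms: none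
Why: Carbodiimide (Steglich-type) esterification of the only free hydroxyl.

Step 16
Reactants: 23 acrylate ester
Product: 24 (5R)-3-(bromomethyl)-5-[(2Z,5Z,7R)-7,8-bis[(tert-butyldimethylsilyl)oxy]-2,6-dimethylocta-2,5-dien-1-yl]furan-2(5H)-one
Conditions: second-generation Grubbs catalyst (cat.), CH2Cl2 (0.005 M), 40 °C
Reagents that add atoms: none
Why: Ring-closing metathesis between the vinyl group and the 1,1-disubstituted acrylate closes the butenolide; the trisubstituted alkenes are too hindered to compete.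

Step 17
Reactants: 24 bis-silyl butenolide bromide
Product: 25 (5R)-3-(bromomethyl)-5-[(2Z,5Z,7R)-7-[(tert-butyldimethylsilyl)oxy]-8-hydroxy-2,6-dimethylocta-2,5-dien-1-yl]furan-2(5H)-one
Conditions: camphorsulfonic acid (cat.), MeOH/CH2Cl2 1:1, 0 °C
Reagents that add atoms: none
Why: Acid-catalysed methanolysis cleaves the primary silyl ether much faster than the secondary one.

Step 18
Reactants: 25 primary alcohol
Product: 26 (2R,3Z,6Z)-8-[(2R)-4-(bromomethyl)-5-oxo-2,5-dihydrofuran-2-yl]-2-[(tert-butyldimethylsilyl)oxy]-3,7-dimethylocta-3,6-dienal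
Conditions: Dess–Martin periodinane, CH2Cl2, 0 °C → rt
Reagents that add atoms: none
Why: Dess–Martin oxidation gives the α-silyloxy aldehyde under non-basic conditions, which should avoid epimerisation and tolerates the allylic bromide.

Step 19
Reactants: 26 bromomethyl-butenolide aldehyde
Product: 28 (3aR,4R,5R,6Z,9Z,11aR)-5-[(tert-butyldimethylsilyl)oxy]-4-hydroxy-6,10-dimethyl-3-methylidene-3a,4,5,8,11,11a-hexahydrocyclodeca[b]furan-2(3H)-one, via allyl-CrCl2 species 27 (not isolated)
Conditions: CrCl2 (10 equiv), THF, rt, slow addition of 26 (final 0.002 M)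
Reagents that add atoms: none
Why: Two CrCl2 reduce the allylic C–Br bond to an allylic trivalent-chromium species, which adds to the aldehyde through its γ-carbon (C3a) in a closed six-membered Zimmerman–Traxler transition state; this forms the C3a–C4 bond, closes the ten-membered carbocycle and turns the Cr-bound CH2 into the exocyclic methylidene (Nozaki–Hiyama–Kishi allylation, SE2′). The closest known reaction type is the CrCl2-mediated macrocyclisation of 2-(bromomethyl)acrylate-type bromides onto aldehydes to ten-membered germacranolide rings, together with metal-mediated additions of 3-(bromomethyl)furan-2(5H)-ones to aldehydes. The ring closes in a 10-exo-trig mode: the carbonyl oxygen stays outside the new ring, as do C3 and its CH2. C3a is controlled by C11a: the side chain on the butenolide blocks one face, so the aldehyde should add anti to it and the lactone becomes trans-fused (3aR). C4 is controlled by the ring-locked geometry of the allyl unit (C11a trans to CH2–Cr, an E-type γ-substituted reagent): the chair with the C5 chain equatorial and the C5–OSi bond anti to the forming bond gives the anti adduct, the 4R carbinol, which is the C4 epimer of the target and is inverted in step 20. The step needs γ- over α-attack and cyclisation over oligomerisation; the cyclic transition state secures the first, slow addition at high dilution the second.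

Step 20
Reactants: 28 macrocyclic 4R carbinol
Product: 29 (3aS,4S,5R,6Z,9Z,11aR)-5-[(tert-butyldimethylsilyl)oxy]-6,10-dimethyl-3-methylidene-2-oxo-2,3,3a,4,5,8,11,11a-octahydrocyclodeca[b]furan-4-yl pyridine-2-carboxylate
Conditions: pyridine-2-carboxylic acid, PPh3, DIAD, THF, 0 °C → rt
Reagents that add atoms: pyridine-2-carboxylic acid, OC(=O)c1ccccn1
Why: Mitsunobu reaction: SN2 displacement of the activated C4 oxygen by the carboxylate inverts C4 to the configuration of the target, and the picolinate masks this oxygen for the next two steps (the 3a descriptor changes by priority only).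

Step 21
Reactants: 29 silyl ether picolinate
Product: 30 (3aS,4S,5R,6Z,9Z,11aR)-5-hydroxy-6,10-dimethyl-3-methylidene-2-oxo-2,3,3a,4,5,8,11,11a-octahydrocyclodeca[b]furan-4-yl pyridine-2-carboxylate
Conditions: HF·pyridine, pyridine, THF, 0 °C → rt
Reagents that add atoms: none
Why: Fluoride cleavage of the secondary silyl ether under buffered conditions that the ester and the α-methylidene lactone should survive.

Step 22
Reactants: 30 C5 alcohol; 19 (2R,3R)-epoxy acid
Product: 32 (3aS,4S,5R,6Z,9Z,11aR)-5-{[(2R,3R)-2,3-dimethyloxirane-2-carbonyl]oxy}-6,10-dimethyl-3-methylidene-2-oxo-2,3,3a,4,5,8,11,11a-octahydrocyclodeca[b]furan-4-yl pyridine-2-carboxylate, via mixed anhydride 31 (not isolated)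
Conditions: 19, 2,4,6-trichlorobenzoyl chloride, Et3N, THF, rt; then 30, DMAP, toluene, rt
Reagents that add atoms: none
Why: Yamaguchi esterification through the mixed anhydride acylates the allylic C5 hydroxyl with retention at every centre.

Step 23
Reactants: 32 diester
Product: 33 (3aR,4S,5R,6Z,9Z,11aR)-4-hydroxy-6,10-dimethyl-3-methylidene-2-oxo-2,3,3a,4,5,8,11,11a-octahydrocyclodeca[b]furan-5-yl (2R,3R)-2,3-dimethyloxirane-2-carboxylate
Conditions: Cu(OAc)2 (cat.), MeOH/CH2Cl2, rt
Reagents that add atoms: none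
Why: Chelation-assisted methanolysis of the picolinate under neutral conditions should free the C4 hydroxyl without acyl migration, oxirane opening or addition to the α-methylidene lactone.

**Compound list**

1 | methyl (4S)-2,2-dimethyl-1,3-dioxolane-4-carboxylate | COC(=O)[C@@H]1COC(C)(C)O1 | starting material
2 | methyl (2S)-2,3-dihydroxypropanoate | COC(=O)[C@@H](O)CO | intermediate
3 | methyl (2S)-2,3-bis[(tert-butyldimethylsilyl)oxy]propanoate | COC(=O)[C@@H](O[Si](C)(C)C(C)(C)C)CO[Si](C)(C)C(C)(C)C | intermediate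
4 | (2S)-2,3-bis[(tert-butyldimethylsilyl)oxy]-N-methoxy-N-methylpropanamide | CON(C)C(=O)[C@@H](O[Si](C)(C)C(C)(C)C)CO[Si](C)(C)C(C)(C)C | intermediate
5 | (3S)-3,4-bis[(tert-butyldimethylsilyl)oxy]butan-2-one | CC(=O)[C@@H](O[Si](C)(C)C(C)(C)C)CO[Si](C)(C)C(C)(C)C | intermediate
6 | 3-[(tert-butyldimethylsilyl)oxy]propanal | O=CCCO[Si](C)(C)C(C)(C)C | starting material
7 | tert-butyl{[(3Z)-4-iodopent-3-en-1-yl]oxy}dimethylsilane | C/C(I)=C/CCO[Si](C)(C)C(C)(C)C | intermediate
8 | (2R)-2-(chloromethyl)oxirane | ClC[C@H]1CO1 | starting material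
9 | (2E)-5-[(tert-butyldimethylsilyl)oxy]pent-2-en-2-yllithium (lithium cis to the chain, geometry of 7 retained) | C/C([Li])=C/CCO[Si](C)(C)C(C)(C)C | intermediate (not isolated)
10 | (2R,4Z)-7-[(tert-butyldimethylsilyl)oxy]-1-chloro-4-methylhept-4-en-2-ol | ClC[C@H](O)C/C(C)=C\CCO[Si](C)(C)C(C)(C)C | intermediate
11 | tert-butyldimethyl({(3Z)-4-methyl-5-[(2R)-oxiran-2-yl]pent-3-en-1-yl}oxy)silane | C1O[C@@H]1C/C(C)=C\CCO[Si](C)(C)C(C)(C)C | intermediate (not isolated)
12 | (3R,5Z)-8-[(tert-butyldimethylsilyl)oxy]-5-methylocta-1,5-dien-3-ol | C=C[C@H](O)C/C(C)=C\CCO[Si](C)(C)C(C)(C)C | intermediate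
13 | (3R,5Z)-5-methylocta-1,5-diene-3,8-diol | C=C[C@H](O)C/C(C)=C\CCO | intermediate
14 | (3R,5Z)-8-iodo-5-methylocta-1,5-dien-3-ol | C=C[C@H](O)C/C(C)=C\CCI | intermediate
15 | [(3Z,6R)-6-hydroxy-4-methylocta-3,7-dien-1-yl]triphenylphosphonium iodide | C=C[C@H](O)C/C(C)=C\CC[P+](c1ccccc1)(c1ccccc1)c1ccccc1.[I-] | intermediate
16 | methyl (2Z)-2-methylbut-2-enoate | C/C=C(/C)C(=O)OC | starting material
17 | (2Z)-2-methylbut-2-en-1-ol | C/C=C(/C)CO | intermediate
18 | [(2S,3R)-2,3-dimethyloxiran-2-yl]methanol | OC[C@]1(C)O[C@@H]1C | intermediate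
19 | (2R,3R)-2,3-dimethyloxirane-2-carboxylic acid | OC(=O)[C@]1(C)O[C@@H]1C | intermediate
20 | potassium (3R,5Z)-5-methyl-8-(triphenyl-λ5-phosphanylidene)octa-1,5-dien-3-olate | C=C[C@H]([O-])C/C(C)=C\CC=P(c1ccccc1)(c1ccccc1)c1ccccc1.[K+] | intermediate (not isolated)
21 | (3R,5Z,8Z,10R)-10,11-bis[(tert-butyldimethylsilyl)oxy]-5,9-dimethylundeca-1,5,8-trien-3-ol | CC(C)(C)[Si](C)(C)OC[C@H](O[Si](C)(C)C(C)(C)C)/C(C)=C\C/C=C(C)\C[C@@H](O)C=C | intermediate
22 | 2-(bromomethyl)prop-2-enoic acid | C=C(CBr)C(=O)O | starting material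
23 | (3R,5Z,8Z,10R)-10,11-bis[(tert-butyldimethylsilyl)oxy]-5,9-dimethylundeca-1,5,8-trien-3-yl 2-(bromomethyl)prop-2-enoate | CC(C)(C)[Si](C)(C)OC[C@H](O[Si](C)(C)C(C)(C)C)/C(C)=C\C/C=C(C)\C[C@@H](OC(=O)C(=C)CBr)C=C | intermediate
24 | (5R)-3-(bromomethyl)-5-[(2Z,5Z,7R)-7,8-bis[(tert-butyldimethylsilyl)oxy]-2,6-dimethylocta-2,5-dien-1-yl]furan-2(5H)-one | CC(C)(C)[Si](C)(C)OC[C@H](O[Si](C)(C)C(C)(C)C)/C(C)=C\C/C=C(C)\C[C@H]1OC(=O)C(CBr)=C1 | intermediate
25 | (5R)-3-(bromomethyl)-5-[(2Z,5Z,7R)-7-[(tert-butyldimethylsilyl)oxy]-8-hydroxy-2,6-dimethylocta-2,5-dien-1-yl]furan-2(5H)-one | OC[C@H](O[Si](C)(C)C(C)(C)C)/C(C)=C\C/C=C(C)\C[C@H]1OC(=O)C(CBr)=C1 | intermediate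
26 | (2R,3Z,6Z)-8-[(2R)-4-(bromomethyl)-5-oxo-2,5-dihydrofuran-2-yl]-2-[(tert-butyldimethylsilyl)oxy]-3,7-dimethylocta-3,6-dienal | O=C[C@H](O[Si](C)(C)C(C)(C)C)/C(C)=C\C/C=C(C)\C[C@H]1OC(=O)C(CBr)=C1 | intermediate
27 | {(5R)-5-[(2Z,5Z,7R)-7-[(tert-butyldimethylsilyl)oxy]-2,6-dimethyl-8-oxoocta-2,5-dien-1-yl]-2-oxo-2,5-dihydrofuran-3-yl}methyl-CrCl2 (allylic organochromium, trivalent chromium) | O=C[C@H](O[Si](C)(C)C(C)(C)C)/C(C)=C\C/C=C(C)\C[C@H]1OC(=O)C(C[Cr](Cl)Cl)=C1 | intermediate (not isolated)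
28 | (3aR,4R,5R,6Z,9Z,11aR)-5-[(tert-butyldimethylsilyl)oxy]-4-hydroxy-6,10-dimethyl-3-methylidene-3a,4,5,8,11,11a-hexahydrocyclodeca[b]furan-2(3H)-one | C=C1C(=O)O[C@@H]2C/C(C)=C\C/C=C(/C)[C@@H](O[Si](C)(C)C(C)(C)C)[C@H](O)[C@@H]12 | intermediate
29 | (3aS,4S,5R,6Z,9Z,11aR)-5-[(tert-butyldimethylsilyl)oxy]-6,10-dimethyl-3-methylidene-2-oxo-2,3,3a,4,5,8,11,11a-octahydrocyclodeca[b]furan-4-yl pyridine-2-carboxylate | C=C1C(=O)O[C@@H]2C/C(C)=C\C/C=C(/C)[C@@H](O[Si](C)(C)C(C)(C)C)[C@@H](OC(=O)c3ccccn3)[C@@H]12 | intermediate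
30 | (3aS,4S,5R,6Z,9Z,11aR)-5-hydroxy-6,10-dimethyl-3-methylidene-2-oxo-2,3,3a,4,5,8,11,11a-octahydrocyclodeca[b]furan-4-yl pyridine-2-carboxylate | C=C1C(=O)O[C@@H]2C/C(C)=C\C/C=C(/C)[C@@H](O)[C@@H](OC(=O)c3ccccn3)[C@@H]12 | intermediate
31 | (2R,3R)-2,3-dimethyloxirane-2-carboxylic 2,4,6-trichlorobenzoic anhydride | O=C(OC(=O)c1c(Cl)cc(Cl)cc1Cl)[C@]1(C)O[C@@H]1C | intermediate (not isolated)
32 | (3aS,4S,5R,6Z,9Z,11aR)-5-{[(2R,3R)-2,3-dimethyloxirane-2-carbonyl]oxy}-6,10-dimethyl-3-methylidene-2-oxo-2,3,3a,4,5,8,11,11a-octahydrocyclodeca[b]furan-4-yl pyridine-2-carboxylate | C=C1C(=O)O[C@@H]2C/C(C)=C\C/C=C(/C)[C@@H](OC(=O)[C@]3(C)O[C@@H]3C)[C@@H](OC(=O)c3ccccn3)[C@@H]12 | intermediate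
33 | (3aR,4S,5R,6Z,9Z,11aR)-4-hydroxy-6,10-dimethyl-3-methylidene-2-oxo-2,3,3a,4,5,8,11,11a-octahydrocyclodeca[b]furan-5-yl (2R,3R)-2,3-dimethyloxirane-2-carboxylate | C=C1C(=O)O[C@@H]2C/C(C)=C\C/C=C(/C)[C@@H](OC(=O)[C@]3(C)O[C@@H]3C)[C@@H](O)[C@@H]12 | target

**Totals and risks**

Total step count: 23. Longest linear sequence: 16 steps (steps 5–10, then 14–23, from 6).

Steps most likely to fail:

Step 19. The facial selectivity at the aldehyde may be reversed if a transannular conformation of the forming ten-membered ring overrides the chair preference; cyclisation may also be outrun by intermolecular coupling. Fallback for the first case, setting out from 26: the same closure then gives the 4S carbinol (3aR,4S,5R,6Z,9Z,11aR)-5-[(tert-butyldimethylsilyl)oxy]-4-hydroxy-6,10-dimethyl-3-methylidene-3a,4,5,8,11,11a-hexahydrocyclodeca[b]furan-2(3H)-one F1. This is esterified with retention (pyridine-2-carboxylic acid, DIC, DMAP, CH2Cl2) instead of with inversion, and the route is rejoined at 29.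

Step 20. The activated C4 oxygen may be lost by elimination, or substitution at the hindered carbinol between C3a and the silyloxy-bearing C5 may not occur. Fallback setting out from 28: sulfonylation (Tf2O, pyridine, CH2Cl2, −78 °C) gives the triflate (3aS,4R,5R,6Z,9Z,11aR)-5-[(tert-butyldimethylsilyl)oxy]-6,10-dimethyl-3-methylidene-2-oxo-2,3,3a,4,5,8,11,11a-octahydrocyclodeca[b]furan-4-yl trifluoromethanesulfonate F2. Displacement in a separate SN2 step with CsO2C-2-pyridyl (caesium pyridine-2-carboxylate, 18-crown-6, toluene, rt) returns to 29.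

Step 16. The metathesis catalyst may be consumed by the allylic bromide, or the bromomethyl alkene may enter cross-metathesis before ring closure. Fallback setting out from 21: acylation with acryloyl chloride (Et3N, CH2Cl2) gives the acrylate (3R,5Z,8Z,10R)-10,11-bis[(tert-butyldimethylsilyl)oxy]-5,9-dimethylundeca-1,5,8-trien-3-yl prop-2-enoate F3. Ring-closing metathesis (second-generation Grubbs catalyst) gives the unsubstituted butenolide (5R)-5-[(2Z,5Z,7R)-7,8-bis[(tert-butyldimethylsilyl)oxy]-2,6-dimethylocta-2,5-dien-1-yl]furan-2(5H)-one F4. Morita–Baylis–Hillman hydroxymethylation (aqueous formaldehyde, PBu3 cat., THF) gives (5R)-5-[(2Z,5Z,7R)-7,8-bis[(tert-butyldimethylsilyl)oxy]-2,6-dimethylocta-2,5-dien-1-yl]-3-(hydroxymethyl)furan-2(5H)-one F5, and Appel bromination (CBr4, PPh3, CH2Cl2) returns to 24.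

**Further compounds**

F1 | step 19 | (3aR,4S,5R,6Z,9Z,11aR)-5-[(tert-butyldimethylsilyl)oxy]-4-hydroxy-6,10-dimethyl-3-methylidene-3a,4,5,8,11,11a-hexahydrocyclodeca[b]furan-2(3H)-one | C=C1C(=O)O[C@@H]2C/C(C)=C\C/C=C(/C)[C@@H](O[Si](C)(C)C(C)(C)C)[C@@H](O)[C@@H]12
F2 | step 20 | (3aS,4R,5R,6Z,9Z,11aR)-5-[(tert-butyldimethylsilyl)oxy]-6,10-dimethyl-3-methylidene-2-oxo-2,3,3a,4,5,8,11,11a-octahydrocyclodeca[b]furan-4-yl trifluoromethanesulfonate | C=C1C(=O)O[C@@H]2C/C(C)=C\C/C=C(/C)[C@@H](O[Si](C)(C)C(C)(C)C)[C@H](OS(=O)(=O)C(F)(F)F)[C@@H]12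
F3 | step 16 | (3R,5Z,8Z,10R)-10,11-bis[(tert-butyldimethylsilyl)oxy]-5,9-dimethylundeca-1,5,8-trien-3-yl prop-2-enoate | CC(C)(C)[Si](C)(C)OC[C@H](O[Si](C)(C)C(C)(C)C)/C(C)=C\C/C=C(C)\C[C@@H](OC(=O)C=C)C=C
F4 | step 16 | (5R)-5-[(2Z,5Z,7R)-7,8-bis[(tert-butyldimethylsilyl)oxy]-2,6-dimethylocta-2,5-dien-1-yl]furan-2(5H)-one | CC(C)(C)[Si](C)(C)OC[C@H](O[Si](C)(C)C(C)(C)C)/C(C)=C\C/C=C(C)\C[C@H]1OC(=O)C=C1
F5 | step 16 | (5R)-5-[(2Z,5Z,7R)-7,8-bis[(tert-butyldimethylsilyl)oxy]-2,6-dimethylocta-2,5-dien-1-yl]-3-(hydroxymethyl)furan-2(5H)-one | CC(C)(C)[Si](C)(C)OC[C@H](O[Si](C)(C)C(C)(C)C)/C(C)=C\C/C=C(C)\C[C@H]1OC(=O)C(CO)=C1
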